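**Retrosynthetic overview**
1. Target 31 ⇐ global desilylation and triacetylation of the silylated 2-chloro-4-siloxycyclopent-2-enone 29; the carbocycle (ring C8–C12) is the last ring made.
2. 29 ⇐ intramolecular Horner–Wadsworth–Emmons closure of the acyclic α-chloro-β-ketophosphonate aldehyde 28. The feature used is the chloro-alkene C10(Cl)=C11 of ring C8–C12, which lies between the C9 ketone and C11, an aldehyde-level carbon on the quaternary carbinol C12.
3. 28 ⇐ C9 aldehyde + dimethyl (chloromethyl)phosphonate; the C11 aldehyde comes from the reduced carbonyl of a γ-lactone.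
4. That temporary γ-lactone (O–C11–C12–C8–C7, made first as a butenolide and opened again) is the stereochemical template: anti conjugate addition of lithiodithiane (C9) sets C8, enolate allylation brings C13–C20, enolate hydroxylation sets C12.
5. Butenolide ⇐ D-xylono-1,4-lactone (C4–C8, carrying the C5–C7 triol) by a C1–C3 Wittig reaction at C4 and a C11–C12 Wittig reaction at C8.

Key step: step 17

Remark: D-xylono-1,4-lactone (the commercial bromine-water oxidation product of D-xylose) is taken as the chiral-pool material, and C1 is carried as the free acid until step 11 so that it can be neither enolised nor reduced.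
Atom labels C1–C20 follow the prostanoid numbering of the target (C1 ester carbon, ring C8–C12, C20 terminal methyl). TBS = tert-butyldimethylsilyl, TES = triethylsilyl. Stereochemistry of every compound is fixed by its SMILES in the compound list.

**Route**

Step 1
Reactants: 1 D-xylono-1,4-lactone
Product: 2 2,3,5-tris-O-TBS-D-xylono-1,4-lactone
Conditions: TBSCl, imidazole, DMF, 40 °C
Reagents that add atoms: tert-butyldimethylsilyl chloride, CC(C)(C)[Si](C)(C)Cl
Why: Standard silyl ether formation on all three hydroxyls; no stereocentre is touched, and lactone C2, C3, C4 become C5, C6, C7 of the target.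

Step 2
Reactants: 2 2,3,5-tris-O-TBS-D-xylono-1,4-lactone
Product: 3 2,3,5-tris-O-TBS-D-xylofuranose (lactol, anomeric mixture)
Conditions: iBu2AlH, CH2Cl2, −78 °C; aq KNaC4H4O6
Reagents that add atoms: none
Why: Partial hydride reduction of a γ-lactone stops at the lactol because the tetrahedral aluminium hemiacetal is stable at −78 °C.

Step 3
Reactants: 3 2,3,5-tris-O-TBS-D-xylofuranose; 4 (2-carboxyethyl)triphenylphosphonium bromide
Product: 6 (Z)-5,6,8-tris-O-TBS-2,3,4-trideoxy-D-xylo-oct-3-enonic acid (free 7-OH), via carboxylate ylide 5 (not isolated)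
Conditions: 4, LiN(SiMe3)2, THF, −78 → 0 °C; then 3, −78 °C → rt; aq citric acid
Reagents that add atoms: none
Why: Wittig olefination of the lactol through its open hydroxy-aldehyde form adds C1–C3 and frees only the former ring oxygen (C7–OH), which is thereby differentiated from the three silylated oxygens; the lithium counter-ion and low temperature are chosen to suppress O→O silyl migration, and the alkene geometry is irrelevant.

Step 4
Reactants: 6 (Z)-5,6,8-tris-O-TBS-2,3,4-trideoxy-D-xylo-oct-3-enonic acid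
Product: 7 5,6,8-tris-O-TBS-2,3,4-trideoxy-D-xylo-octonic acid (free 7-OH)
Conditions: H2 (1 atm), 10% Pd/C, EtOAc, rt
Reagents that add atoms: none
Why: Heterogeneous catalytic hydrogenation saturates the only C=C bond at a stage where no other alkene, sulfur or halogen is present.

Step 5
Reactants: 7 5,6,8-tris-O-TBS-2,3,4-trideoxy-D-xylo-octonic acid
Product: 8 5,6-bis-O-TBS-2,3,4-trideoxy-D-xylo-octonic acid (7,8-diol)
Conditions: HF·pyridine, pyridine, THF, 0 °C
Reagents that add atoms: none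
Why: Buffered fluoride desilylation should cleave the unhindered primary TBS ether much faster than the two flanked secondary ones.

Step 6
Reactants: 8 5,6-bis-O-TBS-2,3,4-trideoxy-D-xylo-octonic acid; 9 methyl (triphenylphosphoranylidene)acetate
Product: 12 butenolide acid 6-(5-oxo-2,5-dihydrofuran-2-yl)-5,6-bis(TBS-oxy)hexanoic acid (D-xylo over C5/C6/C7), via α-hydroxy aldehyde 10 (not isolated), via Z-hydroxy enoate 11 (not isolated)
Conditions: TEMPO (cat.), PhI(OAc)2, CH2Cl2, rt; then 9, MeOH, 0 °C → rt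
Reagents that add atoms: none
Why: Nitroxyl-catalysed oxidation takes the primary alcohol of the diol selectively, the α-hydroxy aldehyde undergoes a Wittig reaction that is Z-selective in methanol, and the (Z)-γ-hydroxy enoate lactonises spontaneously, with C7 untouched.

Step 7
Reactants: 13 (Z)-oct-2-en-1-ol
Product: 14 (Z)-1-bromooct-2-ene
Conditions: CBr4, PPh3, CH2Cl2, 0 °C
Reagents that add atoms: tetrabromomethane, BrC(Br)(Br)Br
Why: Appel bromination of a primary allylic alcohol proceeds by SN2 at low temperature without allylic transposition or Z/E isomerisation.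

Step 8
Reactants: 12 butenolide acid; 15 1,3-dithiane; 14 (Z)-1-bromooct-2-ene
Product: 18 lactone acid with C8 dithianyl trans to the C7 chain and C12 octenyl trans to dithianyl, via 2-lithio-1,3-dithiane 16 (not isolated), via dilithium lactone enolate 17 (not isolated)
Conditions: 15, n-C4H9Li, THF, −30 °C; 12 (2.1 equiv of anion per 12), −78 °C; then 14, −78 → −30 °C; aq citric acid
Reagents that add atoms: none
Why: Tandem conjugate addition–enolate alkylation: after the first equivalent of anion has only deprotonated the acid, lithiodithiane adds 1,4 to the butenolide anti to the bulky C7 substituent and so sets C8, and the enolate is C-allylated anti to the new dithianyl group (the C12 configuration is provisional).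

Step 9
Reactants: 18 lactone acid
Product: 19 α-hydroxy lactone acid (C12–OH trans to dithianyl, octenyl cis to dithianyl)
Conditions: LiN(iPr)2 (2.3 equiv), THF, −78 °C; 3-phenyl-2-(phenylsulfonyl)oxaziridine, −78 °C; AcOH
Reagents that add atoms: 3-phenyl-2-(phenylsulfonyl)oxaziridine, O=S(=O)(c1ccccc1)N1OC1c1ccccc1
Why: Davis enolate oxidation: the carboxylate blocks enolisation at C2 so only the C11–C12 lactone enolate forms, and the oxaziridine attacks the face anti to the adjacent dithianyl group, which places the hydroxyl trans to C9 and gives the C12 configuration of the target.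

Step 10
Reactants: 19 α-hydroxy lactone acid
Product: 20 triol acid (11Z)-8-(1,3-dithian-2-yl)-7,9-dihydroxy-9-(hydroxymethyl)-5,6-bis(TBS-oxy)heptadec-11-enoic acid
Conditions: LiBH4, THF, 0 °C → rt
Reagents that add atoms: none
Why: Borohydride reduction opens the lactone to the C11 primary alcohol and the C7 alcohol while a lithium carboxylate is inert, so C1 stays at the acid level.

Step 11
Reactants: 20 triol acid
Product: 21 triol methyl ester
Conditions: TMSCHN2, MeOH/toluene, 0 °C
Reagents that add atoms: (trimethylsilyl)diazomethane, C[Si](C)(C)C=[N+]=[N-]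
Why: Diazoalkane O-methylation is selective for the carboxylic acid over the three alcohols.

Step 12
Reactants: 21 triol methyl ester
Product: 22 tris-TES ether (C7–OTES, C11–OTES, C12–OTES)
Conditions: TESOTf, 2,6-lutidine, CH2Cl2, −78 → 0 °C
Reagents that add atoms: triethylsilyl trifluoromethanesulfonate, CC[Si](CC)(CC)OS(=O)(=O)C(F)(F)F
Why: Silyl triflate with a hindered pyridine base silylates the primary, the secondary and the hindered tertiary hydroxyl alike.

Step 13
Reactants: 22 tris-TES ether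
Product: 23 C9 aldehyde methyl (11Z)-8-formyl-5,6-bis(TBS-oxy)-7,9-bis(TES-oxy)-9-[(TES-oxy)methyl]heptadec-11-enoate
Conditions: MeI, CaCO3, MeCN/H2O (9:1), 40 °C
Reagents that add atoms: water, O
Why: S-methylation of the dithiane and hydrolysis of the sulfonium salt under carbonate buffering unmask the aldehyde without acid or base, so the silyl ethers, the Z-alkene and the C8 stereocentre should survive.

Step 14
Reactants: 23 C9 aldehyde; 24 dimethyl (chloromethyl)phosphonate
Product: 26 β-hydroxy-α-chlorophosphonate (C9/C10 diastereomers), via lithiated chlorophosphonate 25 (not isolated)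
Conditions: 24, LiN(iPr)2, THF, −78 °C; then 23, −78 °C; AcOH, −78 °C
Reagents that add atoms: none
Why: Carbonyl addition of the α-chlorophosphonate carbanion to the aldehyde is far faster than attack on the methyl ester at −78 °C, and the cold acidic quench stops at the chlorohydrin before Darzens closure or olefination; the new centres at C9 and C10 are uncontrolled and are erased later.

Step 15
Reactants: 26 β-hydroxy-α-chlorophosphonate
Product: 27 C9,C11-diol (primary TES removed)
Conditions: HF·pyridine, pyridine, THF, 0 °C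
Reagents that add atoms: none
Why: Buffered fluoride desilylation should remove the primary TES ether selectively, the secondary C7 and tertiary C12 TES ethers and the secondary TBS ethers being much more hindered.

Step 16
Reactants: 27 C9,C11-diol
Product: 28 α-chloro-β-ketophosphonate aldehyde (C10 epimers)
Conditions: Dess–Martin periodinane, NaHCO3, CH2Cl2, rt
Reagents that add atoms: none
Why: Dess–Martin oxidation converts the secondary carbinol to the C9 ketone and the primary alcohol to the C11 aldehyde in one operation without base, so C8 is not exposed to enolisation.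

Step 17
Reactants: 28 α-chloro-β-ketophosphonate aldehyde
Product: 29 silylated 2-chloro-4-siloxycyclopent-2-enone
Conditions: LiCl, iPr2NEt, MeCN, 0 °C → rt
Reagents that add atoms: none
Why: Intramolecular Horner–Wadsworth–Emmons olefination: lithium-assisted deprotonation by the amine occurs at the doubly activated C10–H, the chelated carbanion adds to the C11 aldehyde, and the oxaphosphetane collapses with loss of dimethyl phosphate to give C10=C11. The closest known reactions are the cyclopentenone-forming cyclisations of β-ketophosphonates onto a 1,4-related carbonyl and the olefinations of α-halo phosphonates that give vinyl halides. Ring C8–C12 closes by 5-exo-trig attack on the aldehyde carbonyl (enolate atoms C9 and C10 inside the new ring), and the five-membered ring enforces the cis alkene. No stereocentre is created, and both C10 epimers of 28 converge because C10 becomes sp2. The step needs deprotonation at C10 in preference to the C8 methine and an aldehyde that cannot enolise; the acidity gap between the chloro-ketophosphonate and the hindered C8–H, and the quaternary silyloxy-bearing C12 next to the aldehyde, secure both. The weak base and short contact time are meant to leave C8 and the β-silyloxy group at C7 untouched.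

Step 18
Reactants: 29 silylated 2-chloro-4-siloxycyclopent-2-enone
Product: 30 5,6,7,12-tetraol (de-acetyl target)
Conditions: HF·pyridine, pyridine, THF, 0 °C → rt
Reagents that add atoms: none
Why: Fluoride-mediated cleavage of all four silyl ethers under mildly acidic conditions should avoid the base-induced β-elimination at C7/C8.

Step 19
Reactants: 30 5,6,7,12-tetraol
Product: 31 methyl (5S,6R,7R)-5,6,7-triacetoxy-7-[(1S,2R)-4-chloro-2-hydroxy-2-[(Z)-oct-2-en-1-yl]-5-oxocyclopent-3-en-1-yl]heptanoate (target; 5S,6R,7R,8S,12R,14Z in prostanoid numbering)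
Conditions: Ac2O, pyridine, 0 °C → rt
Reagents that add atoms: acetic anhydride, CC(=O)OC(C)=O
Why: Acylation without a nucleophilic catalyst esterifies the three secondary hydroxyls while the hindered tertiary C12 hydroxyl stays free.

**Compound list**
1 | D-xylono-1,4-lactone | O=C1[C@H](O)[C@@H](O)[C@@H](CO)O1 | starting material
2 | 2,3,5-tris-O-TBS-D-xylono-1,4-lactone | O=C1[C@H](O[Si](C)(C)C(C)(C)C)[C@@H](O[Si](C)(C)C(C)(C)C)[C@@H](CO[Si](C)(C)C(C)(C)C)O1 | intermediate
3 | 2,3,5-tris-O-TBS-D-xylofuranose (lactol) | OC1[C@H](O[Si](C)(C)C(C)(C)C)[C@@H](O[Si](C)(C)C(C)(C)C)[C@@H](CO[Si](C)(C)C(C)(C)C)O1 | intermediate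
4 | (2-carboxyethyl)triphenylphosphonium bromide | OC(=O)CC[P+](c1ccccc1)(c1ccccc1)c1ccccc1.[Br-] | starting material
5 | lithium 3-(triphenylphosphoranylidene)propanoate (carboxylate ylide) | [Li+].[O-]C(=O)CC=P(c1ccccc1)(c1ccccc1)c1ccccc1 | intermediate
6 | (Z)-5,6,8-tris-O-TBS-2,3,4-trideoxy-D-xylo-oct-3-enonic acid | CC(C)(C)[Si](C)(C)OC[C@@H](O)[C@H](O[Si](C)(C)C(C)(C)C)[C@H](/C=C\CC(=O)O)O[Si](C)(C)C(C)(C)C | intermediate
7 | 5,6,8-tris-O-TBS-2,3,4-trideoxy-D-xylo-octonic acid | CC(C)(C)[Si](C)(C)OC[C@@H](O)[C@H](O[Si](C)(C)C(C)(C)C)[C@H](CCCC(=O)O)O[Si](C)(C)C(C)(C)C | intermediate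
8 | 5,6-bis-O-TBS-2,3,4-trideoxy-D-xylo-octonic acid (7,8-diol) | OC[C@@H](O)[C@H](O[Si](C)(C)C(C)(C)C)[C@H](CCCC(=O)O)O[Si](C)(C)C(C)(C)C | intermediate
9 | methyl (triphenylphosphoranylidene)acetate | COC(=O)C=P(c1ccccc1)(c1ccccc1)c1ccccc1 | starting material
10 | α-hydroxy aldehyde: 7-hydroxy-8-oxo-5,6-bis(TBS-oxy)octanoic acid (D-xylo) | O=C[C@@H](O)[C@H](O[Si](C)(C)C(C)(C)C)[C@H](CCCC(=O)O)O[Si](C)(C)C(C)(C)C | intermediate
11 | Z-hydroxy enoate: 10-methyl hydrogen (8Z)-7-hydroxy-5,6-bis(TBS-oxy)dec-8-enedioate | COC(=O)/C=C\[C@@H](O)[C@H](O[Si](C)(C)C(C)(C)C)[C@H](CCCC(=O)O)O[Si](C)(C)C(C)(C)C | intermediate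
12 | butenolide acid: 6-(5-oxo-2,5-dihydrofuran-2-yl)-5,6-bis(TBS-oxy)hexanoic acid | O=C1C=C[C@@H](O1)[C@H](O[Si](C)(C)C(C)(C)C)[C@H](CCCC(=O)O)O[Si](C)(C)C(C)(C)C | intermediate
13 | (Z)-oct-2-en-1-ol | CCCCC/C=C\CO | starting material
14 | (Z)-1-bromooct-2-ene | CCCCC/C=C\CBr | intermediate
15 | 1,3-dithiane | C1CSCSC1 | starting material
16 | 2-lithio-1,3-dithiane | [Li]C1SCCCS1 | intermediate
17 | dilithium lactone enolate carboxylate | [Li+].[Li+].[O-]C1=C[C@@H](C2SCCCS2)[C@@H](O1)[C@H](O[Si](C)(C)C(C)(C)C)[C@H](CCCC(=O)[O-])O[Si](C)(C)C(C)(C)C | intermediate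
18 | lactone acid: 6-[3-(1,3-dithian-2-yl)-4-[(Z)-oct-2-enyl]-5-oxooxolan-2-yl]-5,6-bis(TBS-oxy)hexanoic acid, ring 2,3-trans-3,4-trans | CCCCC/C=C\C[C@H]1C(=O)O[C@@H]([C@H](O[Si](C)(C)C(C)(C)C)[C@H](CCCC(=O)O)O[Si](C)(C)C(C)(C)C)[C@@H]1C2SCCCS2 | intermediate
19 | α-hydroxy lactone acid: as 18 with 4-hydroxy, OH trans to dithianyl | CCCCC/C=C\C[C@]1(O)C(=O)O[C@@H]([C@H](O[Si](C)(C)C(C)(C)C)[C@H](CCCC(=O)O)O[Si](C)(C)C(C)(C)C)[C@@H]1C2SCCCS2 | intermediate
20 | triol acid: (11Z)-8-(1,3-dithian-2-yl)-7,9-dihydroxy-9-(hydroxymethyl)-5,6-bis(TBS-oxy)heptadec-11-enoic acid | CCCCC/C=C\C[C@](O)(CO)[C@@H](C1SCCCS1)[C@@H](O)[C@H](O[Si](C)(C)C(C)(C)C)[C@H](CCCC(=O)O)O[Si](C)(C)C(C)(C)C | intermediate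
21 | triol methyl ester of 20 | CCCCC/C=C\C[C@](O)(CO)[C@@H](C1SCCCS1)[C@@H](O)[C@H](O[Si](C)(C)C(C)(C)C)[C@H](CCCC(=O)OC)O[Si](C)(C)C(C)(C)C | intermediate
22 | tris-TES ether of 21 | CCCCC/C=C\C[C@](O[Si](CC)(CC)CC)(CO[Si](CC)(CC)CC)[C@@H](C1SCCCS1)[C@@H](O[Si](CC)(CC)CC)[C@H](O[Si](C)(C)C(C)(C)C)[C@H](CCCC(=O)OC)O[Si](C)(C)C(C)(C)C | intermediate
23 | C9 aldehyde: methyl (11Z)-8-formyl-5,6-bis(TBS-oxy)-7,9-bis(TES-oxy)-9-[(TES-oxy)methyl]heptadec-11-enoate | CCCCC/C=C\C[C@](O[Si](CC)(CC)CC)(CO[Si](CC)(CC)CC)[C@@H](C=O)[C@@H](O[Si](CC)(CC)CC)[C@H](O[Si](C)(C)C(C)(C)C)[C@H](CCCC(=O)OC)O[Si](C)(C)C(C)(C)C | intermediate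
24 | dimethyl (chloromethyl)phosphonate | COP(=O)(CCl)OC | starting material
25 | dimethyl [chloro(lithio)methyl]phosphonate | [Li]C(Cl)P(=O)(OC)OC | intermediate
26 | β-hydroxy-α-chlorophosphonate (C9/C10 diastereomers) | CCCCC/C=C\C[C@](O[Si](CC)(CC)CC)(CO[Si](CC)(CC)CC)[C@@H](C(O)C(Cl)P(=O)(OC)OC)[C@@H](O[Si](CC)(CC)CC)[C@H](O[Si](C)(C)C(C)(C)C)[C@H](CCCC(=O)OC)O[Si](C)(C)C(C)(C)C | intermediate
27 | C9,C11-diol | CCCCC/C=C\C[C@](O[Si](CC)(CC)CC)(CO)[C@@H](C(O)C(Cl)P(=O)(OC)OC)[C@@H](O[Si](CC)(CC)CC)[C@H](O[Si](C)(C)C(C)(C)C)[C@H](CCCC(=O)OC)O[Si](C)(C)C(C)(C)C | intermediate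
28 | α-chloro-β-ketophosphonate aldehyde (C10 epimers): methyl (11Z)-8-[2-chloro-2-(dimethoxyphosphoryl)acetyl]-9-formyl-5,6-bis(TBS-oxy)-7,9-bis(TES-oxy)heptadec-11-enoate | CCCCC/C=C\C[C@](O[Si](CC)(CC)CC)(C=O)[C@@H](C(=O)C(Cl)P(=O)(OC)OC)[C@@H](O[Si](CC)(CC)CC)[C@H](O[Si](C)(C)C(C)(C)C)[C@H](CCCC(=O)OC)O[Si](C)(C)C(C)(C)C | intermediate
29 | methyl 5,6-bis(TBS-oxy)-7-(TES-oxy)-7-[4-chloro-2-[(Z)-oct-2-enyl]-5-oxo-2-(TES-oxy)cyclopent-3-en-1-yl]heptanoate | CCCCC/C=C\C[C@]1(O[Si](CC)(CC)CC)C=C(Cl)C(=O)[C@H]1[C@@H](O[Si](CC)(CC)CC)[C@H](O[Si](C)(C)C(C)(C)C)[C@H](CCCC(=O)OC)O[Si](C)(C)C(C)(C)C | intermediate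
30 | 5,6,7,12-tetraol (de-acetyl target) | CCCCC/C=C\C[C@]1(O)C=C(Cl)C(=O)[C@H]1[C@@H](O)[C@H](O)[C@H](CCCC(=O)OC)O | intermediate
31 | methyl (5S,6R,7R)-5,6,7-triacetoxy-7-[(1S,2R)-4-chloro-2-hydroxy-2-[(Z)-oct-2-en-1-yl]-5-oxocyclopent-3-en-1-yl]heptanoate | CCCCC/C=C\C[C@]1(O)C=C(Cl)C(=O)[C@H]1[C@@H](OC(C)=O)[C@H](OC(C)=O)[C@H](CCCC(=O)OC)OC(C)=O | target

**Step count**
Total: 19 steps. Longest linear sequence: 18 steps (steps 1–6 and 8–19, from 1); step 7 is a one-step side branch.

**Three steps most likely to fail**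

Step 17 (key ring closure). The chlorine-stabilised phosphonate carbanion may add too slowly to the hindered neopentyl aldehyde. The longer base contact would then erode C8 by enolisation or expel the C7 silyloxy group by E1cB. The fallback closes the same C10–C11 bond by an aldol reaction of a more nucleophilic enolate and sets out from aldehyde 23. Chloromethyllithium (ClCH2I, MeLi·LiBr, THF, −78 °C, AcOH quench at −78 °C) should give the chlorohydrin F1. Buffered HF·pyridine should free the primary alcohol F2, and Dess–Martin oxidation should give the chloromethyl ketone aldehyde F3. Soft enolisation toward the chlorine-bearing carbon (Bu2BOTf, iPr2NEt, CH2Cl2, −78 → 0 °C) should give the cyclic β-hydroxy-α-chloro ketone F4 by intramolecular boron aldol addition. Dehydration (MsCl, Et3N, −20 °C) returns to the route at 29.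

Step 3 (Wittig reaction on the silylated lactol). Under the basic ylide conditions a silyl group may migrate to the C7 alkoxide freed by ring opening, or the C6 silyloxy group may be lost by β-elimination from the open aldehyde. Either process scrambles the oxygen differentiation on which the butenolide depends. The fallback avoids any free alkoxide and sets out from lactone 2. Opening with MeNH(OMe)·HCl and iPrMgCl (THF, −20 °C) should give the Weinreb amide F5. TESOTf and 2,6-lutidine cap the freed hydroxyl as the C7 TES ether F6, and iBu2AlH (THF, −78 °C) gives the fully protected aldehydo sugar F7. Olefination with ylide 5 gives the alkenoic acid F8, and hydrogenation over Pd/C gives the saturated acid F9. Buffered HF·pyridine removes the primary TBS and the secondary TES ether together and returns to the route at 8.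

Step 6 (one-pot oxidation, olefination and lactonisation). The diol may suffer glycol cleavage or over-oxidation, the α-hydroxy aldehyde may oligomerise, and incomplete Z-selectivity would leave part of the material as an E-enoate that cannot lactonise. The fallback fixes the alkene geometry by ring formation and sets out from 7. Acylation of the free C7 hydroxyl with (diethoxyphosphoryl)acetyl chloride and pyridine, with aqueous NaHCO3 work-up to hydrolyse the mixed anhydride at C1, should give the phosphonoacetate F10. Buffered HF·pyridine frees the primary alcohol F11, and Dess–Martin oxidation gives the α-acyloxy aldehyde F12. Intramolecular Horner–Wadsworth–Emmons closure (LiCl, iPr2NEt, MeCN) returns to the route at 12.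

**Further compounds**
F1 | step 17 | chlorohydrin: methyl (11Z)-8-(2-chloro-1-hydroxyethyl)-5,6-bis(TBS-oxy)-7,9-bis(TES-oxy)-9-[(TES-oxy)methyl]heptadec-11-enoate | CCCCC/C=C\C[C@](O[Si](CC)(CC)CC)(CO[Si](CC)(CC)CC)[C@@H](C(O)CCl)[C@@H](O[Si](CC)(CC)CC)[C@H](O[Si](C)(C)C(C)(C)C)[C@H](CCCC(=O)OC)O[Si](C)(C)C(C)(C)C
F2 | step 17 | primary alcohol of F1 (C11–OH free) | CCCCC/C=C\C[C@](O[Si](CC)(CC)CC)(CO)[C@@H](C(O)CCl)[C@@H](O[Si](CC)(CC)CC)[C@H](O[Si](C)(C)C(C)(C)C)[C@H](CCCC(=O)OC)O[Si](C)(C)C(C)(C)C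
F3 | step 17 | chloromethyl ketone aldehyde | CCCCC/C=C\C[C@](O[Si](CC)(CC)CC)(C=O)[C@@H](C(=O)CCl)[C@@H](O[Si](CC)(CC)CC)[C@H](O[Si](C)(C)C(C)(C)C)[C@H](CCCC(=O)OC)O[Si](C)(C)C(C)(C)C
F4 | step 17 | cyclic β-hydroxy-α-chloro ketone (2-chloro-3-hydroxycyclopentanone, C10/C11 diastereomers) | CCCCC/C=C\C[C@]1(O[Si](CC)(CC)CC)C(O)C(Cl)C(=O)[C@H]1[C@@H](O[Si](CC)(CC)CC)[C@H](O[Si](C)(C)C(C)(C)C)[C@H](CCCC(=O)OC)O[Si](C)(C)C(C)(C)C
F5 | step 3 | N-methoxy-N-methyl-2,3,5-tris-O-TBS-D-xylonamide (4-OH free) | CON(C)C(=O)[C@H](O[Si](C)(C)C(C)(C)C)[C@@H](O[Si](C)(C)C(C)(C)C)[C@H](O)CO[Si](C)(C)C(C)(C)C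
F6 | step 3 | 4-O-TES ether of F5 | CON(C)C(=O)[C@H](O[Si](C)(C)C(C)(C)C)[C@@H](O[Si](C)(C)C(C)(C)C)[C@H](O[Si](CC)(CC)CC)CO[Si](C)(C)C(C)(C)C
F7 | step 3 | 2,3,5-tris-O-TBS-4-O-TES-aldehydo-D-xylose | O=C[C@H](O[Si](C)(C)C(C)(C)C)[C@@H](O[Si](C)(C)C(C)(C)C)[C@H](O[Si](CC)(CC)CC)CO[Si](C)(C)C(C)(C)C
F8 | step 3 | (Z)-5,6,8-tris-O-TBS-7-O-TES-2,3,4-trideoxy-D-xylo-oct-3-enonic acid | OC(=O)C/C=C\[C@H](O[Si](C)(C)C(C)(C)C)[C@@H](O[Si](C)(C)C(C)(C)C)[C@H](O[Si](CC)(CC)CC)CO[Si](C)(C)C(C)(C)C
F9 | step 3 | 5,6,8-tris-O-TBS-7-O-TES-2,3,4-trideoxy-D-xylo-octonic acid | OC(=O)CCC[C@H](O[Si](C)(C)C(C)(C)C)[C@@H](O[Si](C)(C)C(C)(C)C)[C@H](O[Si](CC)(CC)CC)CO[Si](C)(C)C(C)(C)C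
F10 | step 6 | C7 (diethoxyphosphoryl)acetate of 7 | CC(C)(C)[Si](C)(C)OC[C@@H](OC(=O)CP(=O)(OCC)OCC)[C@H](O[Si](C)(C)C(C)(C)C)[C@H](CCCC(=O)O)O[Si](C)(C)C(C)(C)C
F11 | step 6 | C8 primary alcohol of F10 | OC[C@@H](OC(=O)CP(=O)(OCC)OCC)[C@H](O[Si](C)(C)C(C)(C)C)[C@H](CCCC(=O)O)O[Si](C)(C)C(C)(C)C
F12 | step 6 | C8 aldehyde (α-acyloxy aldehyde) | O=C[C@@H](OC(=O)CP(=O)(OCC)OCC)[C@H](O[Si](C)(C)C(C)(C)C)[C@H](CCCC(=O)O)O[Si](C)(C)C(C)(C)C
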